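**Plan**

Labels: ring A carbons in order are a (pentanoyl), b (OH), c (CH3), d (OH), e (CH2 bridge), f (OH); ring B carries, in order, the bridge, OH, butanoyl, OH, CH3 and OCH3.
Feature used: the acyl carbon a and the hydroxyl carbon b are neighbours on a ring whose other four positions are filled, the pattern left when a carboxylic acid adds across an aryne spanning a and b.
Retrosynthesis: cut the four benzyl ethers, then the bond from carbon a to the acyl carbon and the bond from carbon b to oxygen together (aryne plus pentanoic acid), then the bond from the CH2 bridge to ring B (Negishi). This gives a ring A benzylic chloride with SiMe3 on carbon a and triflate on carbon b, and a ring B bromide.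
Forward: both rings come from 2-methylphloroglucinol. Ring B: acylation, 4-O-methylation, benzylation, bromination. Ring A: formylation, para-OH protection, benzylation, deprotection, bromination, reduction, retro-Brook/triflation, chlorination. Then coupling, aryne insertion, hydrogenolysis.
No ring is formed and the target has no stereocentre, so no stereocontrol is needed.

Key step: step 14

Remark: compounds 1, 2 and 21 are taken as purchased; equivalents given are proposals, not results.

**Route**

Step 1
Reactants: 1 2-methylphloroglucinol; 2 butanoyl chloride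
Product: 3 1-(2,4,6-trihydroxy-3-methylphenyl)butan-1-one
Conditions: AlCl3 (3.5 equiv), PhNO2–CH2Cl2, 0 to 50 °C; then ice/aq. HCl
Reagents that add atoms: none
Why: Friedel–Crafts acylation; the two unsubstituted carbons of 1 are equivalent and the first acyl group deactivates the ring, so a single monoketone should form.

Step 2
Reactants: 3 1-(2,4,6-trihydroxy-3-methylphenyl)butan-1-one
Product: 4 1-(2,6-dihydroxy-4-methoxy-3-methylphenyl)butan-1-one (aspidinol)
Conditions: Me2SO4 (1.0 equiv), K2CO3 (1.0 equiv), acetone, 25 °C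
Reagents that add atoms: dimethyl sulfate, COS(=O)(=O)OC
Why: Williamson O-methylation under acidity control; the 4-hydroxyl para to the ketone is the most acidic and is not hydrogen-bonded to the carbonyl, so one equivalent of base and electrophile should react there.

Step 3
Reactants: 4 1-(2,6-dihydroxy-4-methoxy-3-methylphenyl)butan-1-one
Product: 5 1-[2,6-bis(benzyloxy)-4-methoxy-3-methylphenyl]butan-1-one
Conditions: BnBr (2.5 equiv), K2CO3 (3 equiv), DMF, 60 °C
Reagents that add atoms: benzyl bromide, BrCc1ccccc1
Why: Williamson ether synthesis; excess reagent and heat should etherify both chelated ortho hydroxyls, and K2CO3 in DMF favours O- over C-alkylation.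

Step 4
Reactants: 5 1-[2,6-bis(benzyloxy)-4-methoxy-3-methylphenyl]butan-1-one
Product: 6 1-[2,6-bis(benzyloxy)-3-bromo-4-methoxy-5-methylphenyl]butan-1-one
Conditions: NBS (1.05 equiv), MeCN, 0 to 25 °C
Reagents that add atoms: N-bromosuccinimide, O=C1CCC(=O)N1Br
Why: Electrophilic aromatic bromination; the one free ring position is activated by three alkoxy groups and should react far faster than the ketone α-position.

Step 5
Reactants: 1 2-methylphloroglucinol
Product: 8 2,4,6-trihydroxy-3-methylbenzaldehyde, via iminium chloride 7 (not isolated)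
Conditions: POCl3 (1.1 equiv), DMF (1.2 equiv), EtOAc, 0 to 25 °C; then H2O, 60 °C
Reagents that add atoms: N,N-dimethylformamide, CN(C)C=O; water, O
Why: Vilsmeier–Haack formylation; the chloroiminium ion attacks one of the two equivalent free carbons, and the iminium salt 7 deactivates the ring against a second attack before water hydrolyses it.

Step 6
Reactants: 8 2,4,6-trihydroxy-3-methylbenzaldehyde
Product: 9 2,6-dihydroxy-4-(methoxymethoxy)-3-methylbenzaldehyde
Conditions: MOMCl (1.05 equiv), iPr2NEt (1.1 equiv), THF, 0 °C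
Reagents that add atoms: chloromethyl methyl ether, COCCl
Why: Methoxymethylation of the most acidic phenol; the hydroxyl para to the formyl group (on carbon b of ring A) is a vinylogous acid and not chelated, so it should react ahead of the two hydrogen-bonded ortho hydroxyls.

Step 7
Reactants: 9 2,6-dihydroxy-4-(methoxymethoxy)-3-methylbenzaldehyde
Product: 10 2,6-bis(benzyloxy)-4-(methoxymethoxy)-3-methylbenzaldehyde
Conditions: BnBr (2.5 equiv), K2CO3 (3 equiv), DMF, 60 °C
Reagents that add atoms: benzyl bromide, BrCc1ccccc1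
Why: Williamson benzylation of the two chelated hydroxyls (on carbons d and f of ring A); the MOM acetal and the aldehyde are stable to carbonate.

Step 8
Reactants: 10 2,6-bis(benzyloxy)-4-(methoxymethoxy)-3-methylbenzaldehyde
Product: 11 2,6-bis(benzyloxy)-4-hydroxy-3-methylbenzaldehyde
Conditions: 3 M aq. HCl, THF, 50 °C
Reagents that add atoms: none
Why: Acid hydrolysis of the MOM acetal; the formyl group keeps the ring electron-poor enough for the aryl benzyl ethers to survive, so only the hydroxyl on carbon b is freed.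

Step 9
Reactants: 11 2,6-bis(benzyloxy)-4-hydroxy-3-methylbenzaldehyde
Product: 12 2,6-bis(benzyloxy)-3-bromo-4-hydroxy-5-methylbenzaldehyde
Conditions: NBS (1.02 equiv), CH2Cl2, 0 °C
Reagents that add atoms: N-bromosuccinimide, O=C1CCC(=O)N1Br
Why: Electrophilic aromatic bromination ortho to the free phenol; carbon a is the last unsubstituted ring carbon and is activated by the adjacent hydroxyl and benzyloxy groups.

Step 10
Reactants: 12 2,6-bis(benzyloxy)-3-bromo-4-hydroxy-5-methylbenzaldehyde
Product: 13 3,5-bis(benzyloxy)-2-bromo-4-(hydroxymethyl)-6-methylphenol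
Conditions: NaBH4, THF–MeOH, 0 to 25 °C; aq. NH4Cl work-up, crude product used directly
Reagents that add atoms: none
Why: Borohydride reduction of the aldehyde; the aryl bromide and benzyl ethers are inert, and a cold neutral work-up with direct use of the crude diol should avoid quinone methide formation.

Step 11
Reactants: 13 3,5-bis(benzyloxy)-2-bromo-4-(hydroxymethyl)-6-methylphenol
Product: 17 3,5-bis(benzyloxy)-4-(hydroxymethyl)-2-methyl-6-(trimethylsilyl)phenyl trifluoromethanesulfonate, via bis(trimethylsilyl) ether 14 (not isolated), via lithium 2-silylphenoxide 15 (not isolated), via O-silylated triflate 16 (not isolated)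
Conditions: HMDS, (NH4)2SO4 (cat.), THF, 65 °C, evaporate; n-BuLi (1.1 equiv), THF, –78 °C; PhNTf2, –78 to 25 °C; then 0.5 M aq. HCl, THF, 0 °C
Reagents that add atoms: hexamethyldisilazane, C[Si](C)(C)N[Si](C)(C)C; N-phenylbis(trifluoromethanesulfonimide), O=S(=O)(N(c1ccccc1)S(=O)(=O)C(F)(F)F)C(F)(F)F
Why: Bromine–lithium exchange followed by retro-Brook rearrangement; after both hydroxyls are silylated, n-BuLi exchanges the bromine on carbon a, the SiMe3 group on the oxygen of carbon b shifts to the adjacent carbanion, PhNTf2 (chosen over Tf2O because it spares the benzylic silyl ether) triflates the phenoxide, and dilute acid removes only the primary O–SiMe3 group.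

Step 12
Reactants: 17 3,5-bis(benzyloxy)-4-(hydroxymethyl)-2-methyl-6-(trimethylsilyl)phenyl trifluoromethanesulfonate
Product: 18 3,5-bis(benzyloxy)-4-(chloromethyl)-2-methyl-6-(trimethylsilyl)phenyl trifluoromethanesulfonate
Conditions: PPh3, NCS, THF, 0 to 25 °C
Reagents that add atoms: N-chlorosuccinimide, ClN1C(=O)CCC1=O
Why: Appel-type chlorination via the alkoxyphosphonium salt needs neither acid nor base, so the aryl–silicon bond and the triflate are safe, and the para triflate tempers ionisation of the benzylic chloride.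

Step 13
Reactants: 18 3,5-bis(benzyloxy)-4-(chloromethyl)-2-methyl-6-(trimethylsilyl)phenyl trifluoromethanesulfonate; 6 1-[2,6-bis(benzyloxy)-3-bromo-4-methoxy-5-methylphenyl]butan-1-one
Product: 20 3,5-bis(benzyloxy)-4-{[2,4-bis(benzyloxy)-3-butanoyl-6-methoxy-5-methylphenyl]methyl}-2-methyl-6-(trimethylsilyl)phenyl trifluoromethanesulfonate, via benzylzinc chloride 19 (not isolated)
Conditions: Zn dust (activated by BrCH2CH2Br, Me3SiCl), LiCl, THF, 25 °C; solution decanted onto 6 (1.2 equiv), Pd[P(t-Bu)3]2 (5 mol%), THF, 25 to 50 °C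
Reagents that add atoms: none
Why: Negishi cross-coupling; LiCl-assisted zinc insertion gives 19, which tolerates the ketone of 6, zerovalent palladium bearing bulky P(t-Bu)3 should insert into the hindered C–Br bond rather than the doubly flanked aryl triflate, and no fluoride is present to disturb the silyl triflate pair.

Step 14
Reactants: 20 3,5-bis(benzyloxy)-4-{[2,4-bis(benzyloxy)-3-butanoyl-6-methoxy-5-methylphenyl]methyl}-2-methyl-6-(trimethylsilyl)phenyl trifluoromethanesulfonate; 21 pentanoic acid
Product: 23 1-(2,4-bis(benzyloxy)-3-{[2,4-bis(benzyloxy)-3-butanoyl-6-methoxy-5-methylphenyl]methyl}-6-hydroxy-5-methylphenyl)pentan-1-one, via aryne 22 (not isolated)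
Conditions: 21 (1.2 equiv), CsF (5 equiv), THF, 125 °C, sealed tube
Reagents that add atoms: none
Why: Fluoride attacks the silicon on carbon a and triflate leaves from carbon b to release aryne 22; caesium pentanoate adds through oxygen to carbon b, the aryl anion at carbon a attacks the ester carbonyl to give a transient four-membered alkoxide, and its opening gives the ketone on carbon a and the phenoxide on carbon b, so both new skeletal bonds form in one event. The closest known reaction is the fluoride-induced insertion of arynes from ortho-silylaryl triflates into the C–O bond of carboxylic acids to give ortho-hydroxyaryl ketones, applied here to a fully substituted aryne. No ring persists in the product and no stereocentre is created. The step needs oxygen on carbon b and acyl on carbon a: the benzyloxy group on carbon f beside carbon a distorts and polarises the aryne so that the nucleophile adds to the remote carbon b and the charge develops at carbon a next to the inductively withdrawing oxygen, while the methyl on carbon c adds some hindrance but no comparable electronic bias. Acyl transfer must also outrun protonation of the aryl anion, which hot, weakly polar THF with excess CsF and no other proton source should favour. Ring B is a spectator because its ketone is shielded by two ortho benzyloxy groups, it has no O–H, and every other ring position is blocked.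

Step 15
Reactants: 23 1-(2,4-bis(benzyloxy)-3-{[2,4-bis(benzyloxy)-3-butanoyl-6-methoxy-5-methylphenyl]methyl}-6-hydroxy-5-methylphenyl)pentan-1-one
Product: 24 1-(3-{[3-butanoyl-2,4-dihydroxy-6-methoxy-5-methylphenyl]methyl}-2,4,6-trihydroxy-5-methylphenyl)pentan-1-one (target)
Conditions: H2 (1 atm), 10% Pd/C, EtOAc–MeOH, 25 °C
Reagents that add atoms: none
Why: Catalytic hydrogenolysis of the four aryl benzyl ethers; the hydrogen-bonded aryl ketones and the methyl ether should not be reduced under these mild conditions.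

**Compound list**

1 | 2-methylbenzene-1,3,5-triol (2-methylphloroglucinol) | Cc1c(O)cc(O)cc1O | starting material
2 | butanoyl chloride | CCCC(=O)Cl | starting material
3 | 1-(2,4,6-trihydroxy-3-methylphenyl)butan-1-one | CCCC(=O)c1c(O)cc(O)c(C)c1O | intermediate
4 | 1-(2,6-dihydroxy-4-methoxy-3-methylphenyl)butan-1-one (aspidinol) | CCCC(=O)c1c(O)cc(OC)c(C)c1O | intermediate
5 | 1-[2,6-bis(benzyloxy)-4-methoxy-3-methylphenyl]butan-1-one | CCCC(=O)c1c(OCc2ccccc2)cc(OC)c(C)c1OCc1ccccc1 | intermediate
6 | 1-[2,6-bis(benzyloxy)-3-bromo-4-methoxy-5-methylphenyl]butan-1-one | CCCC(=O)c1c(OCc2ccccc2)c(Br)c(OC)c(C)c1OCc1ccccc1 | intermediate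
7 | dimethyl[(2,4,6-trihydroxy-3-methylphenyl)methylidene]ammonium chloride | C[N+](C)=Cc1c(O)c(C)c(O)cc1O.[Cl-] | intermediate
8 | 2,4,6-trihydroxy-3-methylbenzaldehyde | O=Cc1c(O)c(C)c(O)cc1O | intermediate
9 | 2,6-dihydroxy-4-(methoxymethoxy)-3-methylbenzaldehyde | O=Cc1c(O)c(C)c(OCOC)cc1O | intermediate
10 | 2,6-bis(benzyloxy)-4-(methoxymethoxy)-3-methylbenzaldehyde | O=Cc1c(OCc2ccccc2)c(C)c(OCOC)cc1OCc1ccccc1 | intermediate
11 | 2,6-bis(benzyloxy)-4-hydroxy-3-methylbenzaldehyde | O=Cc1c(OCc2ccccc2)c(C)c(O)cc1OCc1ccccc1 | intermediate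
12 | 2,6-bis(benzyloxy)-3-bromo-4-hydroxy-5-methylbenzaldehyde | O=Cc1c(OCc2ccccc2)c(C)c(O)c(Br)c1OCc1ccccc1 | intermediate
13 | 3,5-bis(benzyloxy)-2-bromo-4-(hydroxymethyl)-6-methylphenol | OCc1c(OCc2ccccc2)c(C)c(O)c(Br)c1OCc1ccccc1 | intermediate
14 | {[2,6-bis(benzyloxy)-3-bromo-5-methyl-4-(trimethylsilyloxy)phenyl]methoxy}trimethylsilane | C[Si](C)(C)OCc1c(OCc2ccccc2)c(C)c(O[Si](C)(C)C)c(Br)c1OCc1ccccc1 | intermediate
15 | lithium 3,5-bis(benzyloxy)-2-methyl-6-(trimethylsilyl)-4-[(trimethylsilyloxy)methyl]phenoxide | C[Si](C)(C)OCc1c(OCc2ccccc2)c(C)c([O-])c([Si](C)(C)C)c1OCc1ccccc1.[Li+] | intermediate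
16 | 3,5-bis(benzyloxy)-2-methyl-6-(trimethylsilyl)-4-[(trimethylsilyloxy)methyl]phenyl trifluoromethanesulfonate | C[Si](C)(C)OCc1c(OCc2ccccc2)c(C)c(OS(=O)(=O)C(F)(F)F)c([Si](C)(C)C)c1OCc1ccccc1 | intermediate
17 | 3,5-bis(benzyloxy)-4-(hydroxymethyl)-2-methyl-6-(trimethylsilyl)phenyl trifluoromethanesulfonate | OCc1c(OCc2ccccc2)c(C)c(OS(=O)(=O)C(F)(F)F)c([Si](C)(C)C)c1OCc1ccccc1 | intermediate
18 | 3,5-bis(benzyloxy)-4-(chloromethyl)-2-methyl-6-(trimethylsilyl)phenyl trifluoromethanesulfonate | ClCc1c(OCc2ccccc2)c(C)c(OS(=O)(=O)C(F)(F)F)c([Si](C)(C)C)c1OCc1ccccc1 | intermediate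
19 | {[2,6-bis(benzyloxy)-3-methyl-4-(trifluoromethanesulfonyloxy)-5-(trimethylsilyl)phenyl]methyl}zinc chloride | Cl[Zn]Cc1c(OCc2ccccc2)c(C)c(OS(=O)(=O)C(F)(F)F)c([Si](C)(C)C)c1OCc1ccccc1 | intermediate
20 | 3,5-bis(benzyloxy)-4-{[2,4-bis(benzyloxy)-3-butanoyl-6-methoxy-5-methylphenyl]methyl}-2-methyl-6-(trimethylsilyl)phenyl trifluoromethanesulfonate | C[Si](C)(C)c1c(OS(=O)(=O)C(F)(F)F)c(C)c(OCc2ccccc2)c(Cc2c(OCc3ccccc3)c(C(=O)CCC)c(OCc3ccccc3)c(C)c2OC)c1OCc1ccccc1 | intermediate
21 | pentanoic acid | CCCCC(=O)O | starting material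
22 | 4,6-bis(benzyloxy)-5-{[2,4-bis(benzyloxy)-3-butanoyl-6-methoxy-5-methylphenyl]methyl}-3-methylbenzyne (triple bond between carbons a and b of ring A) | C1#CC(C)=C(OCc2ccccc2)C(Cc2c(OCc3ccccc3)c(C(=O)CCC)c(OCc3ccccc3)c(C)c2OC)=C1OCc1ccccc1 | intermediate
23 | 1-(2,4-bis(benzyloxy)-3-{[2,4-bis(benzyloxy)-3-butanoyl-6-methoxy-5-methylphenyl]methyl}-6-hydroxy-5-methylphenyl)pentan-1-one | CCCCC(=O)c1c(O)c(C)c(OCc2ccccc2)c(Cc2c(OCc3ccccc3)c(C(=O)CCC)c(OCc3ccccc3)c(C)c2OC)c1OCc1ccccc1 | intermediate
24 | 1-(3-{[3-butanoyl-2,4-dihydroxy-6-methoxy-5-methylphenyl]methyl}-2,4,6-trihydroxy-5-methylphenyl)pentan-1-one | CCCCC(=O)c1c(O)c(C)c(O)c(Cc2c(O)c(C(=O)CCC)c(O)c(C)c2OC)c1O | target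

**Step count and risks**

Total step count: 15. Longest linear sequence: 11 steps (steps 5 to 15, from 1 to 24). The ring B branch (steps 1 to 4) joins at step 13.

Steps most likely to fail:

1. Step 14 (aryne insertion). The aryl anion at carbon a may be protonated by bifluoride or residual acid before it attacks the ester carbonyl, so the reaction stops at O-arylation. The doubly flanked aryne may also be consumed by the solvent or by a neighbouring benzyl ether. Fallback: accept O-arylation as a separate, known step and move the acyl group afterwards. Setting out from 20, CsF and pentanoic acid 21 in MeCN at 25 °C (aryne O-arylation of carboxylic acids) should give 3,5-bis(benzyloxy)-4-{[2,4-bis(benzyloxy)-3-butanoyl-6-methoxy-5-methylphenyl]methyl}-2-methylphenyl pentanoate F1. Hydrogenolysis (H2, Pd/C) would then give 4-{[3-butanoyl-2,4-dihydroxy-6-methoxy-5-methylphenyl]methyl}-3,5-dihydroxy-2-methylphenyl pentanoate F2. A Fries rearrangement (boron trifluoride diethyl etherate, 80 °C) should shift the pentanoyl group to carbon a of ring A, the only unsubstituted ring carbon in the molecule, and the route is rejoined at target 24.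

2. Step 13 (Negishi coupling). Oxidative addition into the doubly ortho-substituted, electron-rich C–Br bond of 6 may be slow, leaving room for homocoupling of 19 or palladium insertion into the aryl triflate. Fallback: make the same bond by electrophilic aromatic substitution instead of cross-coupling. Setting out from chloride 18 and the unbrominated ring B ether 5, whose single free position is activated by three alkoxy groups, a Friedel–Crafts benzylation (ZnCl2 cat., 2,6-di-tert-butylpyridine as proton scavenger, CH2Cl2, 0 °C) should rejoin the route at 20 with no new intermediate.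

3. Step 11 (silylation, retro-Brook shift, triflation). The hydroxybenzylic alcohol 13 may ionise towards a quinone methide before or during silylation, n-BuLi may attack silicon instead of bromine, or triflation of the doubly flanked phenoxide by PhNTf2 may stall. Fallback: keep the benzylic carbon at the aldehyde level, masked as an acetal, until the silyl triflate is in place. Setting out from 12, acetalisation with 1,2-bis(trimethylsilyloxy)ethane and catalytic TMSOTf (CH2Cl2, –78 to –20 °C) should give 3,5-bis(benzyloxy)-2-bromo-4-(1,3-dioxolan-2-yl)-6-methylphenol F3. HMDS would convert it to [3,5-bis(benzyloxy)-2-bromo-4-(1,3-dioxolan-2-yl)-6-methylphenoxy]trimethylsilane F4. n-BuLi at –78 °C should give lithium 3,5-bis(benzyloxy)-4-(1,3-dioxolan-2-yl)-2-methyl-6-(trimethylsilyl)phenoxide F5, which the more reactive Tf2O can now trap as 3,5-bis(benzyloxy)-4-(1,3-dioxolan-2-yl)-2-methyl-6-(trimethylsilyl)phenyl trifluoromethanesulfonate F6. Mild hydrolysis (PPTS, acetone–water) should free 3,5-bis(benzyloxy)-4-formyl-2-methyl-6-(trimethylsilyl)phenyl trifluoromethanesulfonate F7, and NaBH4 reduction rejoins the route at alcohol 17.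

**Further compounds**

F1 | step 14 | 3,5-bis(benzyloxy)-4-{[2,4-bis(benzyloxy)-3-butanoyl-6-methoxy-5-methylphenyl]methyl}-2-methylphenyl pentanoate | CCCCC(=O)Oc1cc(OCc2ccccc2)c(Cc2c(OCc3ccccc3)c(C(=O)CCC)c(OCc3ccccc3)c(C)c2OC)c(OCc2ccccc2)c1C
F2 | step 14 | 4-{[3-butanoyl-2,4-dihydroxy-6-methoxy-5-methylphenyl]methyl}-3,5-dihydroxy-2-methylphenyl pentanoate | CCCCC(=O)Oc1cc(O)c(Cc2c(O)c(C(=O)CCC)c(O)c(C)c2OC)c(O)c1C
F0 | step 13 | none | none
F3 | step 11 | 3,5-bis(benzyloxy)-2-bromo-4-(1,3-dioxolan-2-yl)-6-methylphenol | Oc1c(C)c(OCc2ccccc2)c(C2OCCO2)c(OCc2ccccc2)c1Br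
F4 | step 11 | [3,5-bis(benzyloxy)-2-bromo-4-(1,3-dioxolan-2-yl)-6-methylphenoxy]trimethylsilane | C[Si](C)(C)Oc1c(C)c(OCc2ccccc2)c(C2OCCO2)c(OCc2ccccc2)c1Br
F5 | step 11 | lithium 3,5-bis(benzyloxy)-4-(1,3-dioxolan-2-yl)-2-methyl-6-(trimethylsilyl)phenoxide | [Li+].[O-]c1c(C)c(OCc2ccccc2)c(C2OCCO2)c(OCc2ccccc2)c1[Si](C)(C)C
F6 | step 11 | 3,5-bis(benzyloxy)-4-(1,3-dioxolan-2-yl)-2-methyl-6-(trimethylsilyl)phenyl trifluoromethanesulfonate | C[Si](C)(C)c1c(OS(=O)(=O)C(F)(F)F)c(C)c(OCc2ccccc2)c(C2OCCO2)c1OCc1ccccc1
F7 | step 11 | 3,5-bis(benzyloxy)-4-formyl-2-methyl-6-(trimethylsilyl)phenyl trifluoromethanesulfonate | O=Cc1c(OCc2ccccc2)c(C)c(OS(=O)(=O)C(F)(F)F)c([Si](C)(C)C)c1OCc1ccccc1
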